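**Retrosynthetic overview**
1. Last bond (C2–C1′): B-alkyl Suzuki coupling of a (2Z)-2-bromo-enoate with the 9-BBN adduct of (S)-2-methylpent-4-enyl acetate. The ester α-carbon is the electrophile, and the C2=C3 geometry is fixed in the bromide.
2. Key disconnection (C–C bond at the stereocentre): (S)-2-methylpent-4-enal from propanal and allyltrimethylsilane by organo-SOMO α-allylation. The aldehyde α-carbon reacts as an enolonium-type radical cation, so two normally nucleophilic carbons are joined and the catalyst sets the only stereocentre.
3. Bromo-enoate from (4E)-7-(furan-3-yl)-4-methylhept-4-enal by a bromo-ylide Wittig. The aldehyde comes from geranyl acetate (source of the 6E alkene) by distal epoxidation, Cu-catalysed coupling with 3-furylmethylmagnesium chloride and periodate cleavage.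
4. Rings: none is built. The furan is bought as furan-3-ylmethanol; the only ring made is a transient epoxide (step 4), cleaved in step 6.

Assumption: compound numbers follow first appearance in the numbered steps, a one-pot sequence counts as one step, and the racemic epoxide centre of 10 and 12 is irrelevant because step 6 destroys it.

**Route**

Step 1
Reactants: 1 propanal; 2 allyltrimethylsilane
Product: 4 (S)-2-methylpent-4-en-1-ol, via (S)-2-methylpent-4-enal 3 (not isolated)
Conditions: (2R,5R)-5-benzyl-2-tert-butyl-3-methylimidazolidin-4-one·TFA (20 mol %), (NH4)2Ce(NO3)6 (2 equiv), NaHCO3, DME, −20 °C, 24 h; then NaBH4, MeOH, 0 °C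
Reagents that add atoms: none
Why: Organo-SOMO α-allylation (MacMillan SOMO catalysis): CAN oxidises the catalyst-bound enamine of 1 to a 3π-electron radical cation whose normally nucleophilic α-carbon now acts as an enolonium equivalent and is attacked by the nucleophilic terminus of 2 on the face not shielded by the benzyl group of the (2R,5R)-catalyst (Re face), which sets the (S)-methyl stereocentre (about 90% ee expected by analogy with higher aldehydes), and second oxidation, loss of silicon and hydrolysis give 3, which is reduced at once so that the volatile, epimerisable aldehyde is never handled.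

Step 2
Reactants: 4 (S)-2-methylpent-4-en-1-ol
Product: 5 (S)-2-methylpent-4-en-1-yl acetate
Conditions: Ac2O, pyridine, DMAP (cat.), CH2Cl2, 0 °C → rt
Reagents that add atoms: acetic anhydride CC(=O)OC(C)=O
Why: DMAP-catalysed O-acetylation of a primary alcohol, which does not involve the stereocentre.

Step 3
Reactants: 6 furan-3-ylmethanol
Product: 8 3-(chloromethyl)furan, via furan-3-ylmethyl methanesulfonate 7 (not isolated)
Conditions: MsCl, LiCl, 2,4,6-collidine, DMF, 0 °C; used at once
Reagents that add atoms: methanesulfonyl chloride CS(=O)(=O)Cl (stays only in 7); lithium chloride [Li+].[Cl-]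
Why: Collington–Meyers chlorination, in which the mesylate formed in situ is displaced by chloride (SN2) under non-acidic conditions that the furan tolerates.

Step 4
Reactants: 9 geranyl acetate
Product: 10 (2E)-5-(3,3-dimethyloxiran-2-yl)-3-methylpent-2-en-1-yl acetate (6,7-epoxygeranyl acetate, racemic)
Conditions: mCPBA (1.05 equiv), CH2Cl2, 0 °C
Reagents that add atoms: meta-chloroperoxybenzoic acid OOC(=O)c1cccc(Cl)c1
Why: Prilezhaev epoxidation, selective for the electron-rich 6,7-alkene over the 2,3-alkene deactivated by the allylic acetate; the new epoxide stereocentre is formed racemic and is destroyed in step 6.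

Step 5
Reactants: 8 3-(chloromethyl)furan; 10 6,7-epoxygeranyl acetate
Product: 12 3-[(3E)-6-(3,3-dimethyloxiran-2-yl)-4-methylhex-3-en-1-yl]furan (racemic), via (furan-3-ylmethyl)magnesium chloride 11 (not isolated)
Conditions: Mg, THF, 0 °C → rt; then 10, Li2CuCl4 (3 mol %), THF, −20 → 0 °C
Reagents that add atoms: magnesium [Mg] (stays only in 11)
Why: Grignard formation followed by Cu-catalysed allylic substitution (Kochi/Fouquet–Schlosser coupling) at the α-carbon of the primary allylic acetate with retention of the E alkene, the trisubstituted epoxide being inert to the organocopper at low temperature.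

Step 6
Reactants: 12 3-[(3E)-6-(3,3-dimethyloxiran-2-yl)-4-methylhex-3-en-1-yl]furan
Product: 13 (4E)-7-(furan-3-yl)-4-methylhept-4-enal
Conditions: H5IO6 (1.1 equiv), THF/H2O, 0 °C, 30 min
Reagents that add atoms: none
Why: Acid-mediated epoxide hydrolysis and Malaprade glycol cleavage in one pot give the aldehyde and acetone without touching the trisubstituted alkene or, in a short cold reaction, the furan.

Step 7
Reactants: 13 (4E)-7-(furan-3-yl)-4-methylhept-4-enal; 14 methyl (triphenylphosphoranylidene)acetate
Product: 16 methyl (2Z,6E)-2-bromo-9-(furan-3-yl)-6-methylnona-2,6-dienoate, via methyl bromo(triphenylphosphoranylidene)acetate 15 (not isolated)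
Conditions: 14 (1.3 equiv), NBS (1.25 equiv), CH2Cl2, −20 °C, 30 min; then 13, rt, 12 h
Reagents that add atoms: N-bromosuccinimide O=C1CCC(=O)N1Br
Why: Bromination of the stabilised ylide (NBS is fully consumed before 13 is added, which protects the furan) followed by Wittig olefination, in which the stabilised bromo-ylide places the aldehyde residue trans to the ester and so gives the (Z)-α-bromo-enoate.

Step 8
Reactants: 5 (S)-2-methylpent-4-en-1-yl acetate; 16 methyl (2Z,6E)-2-bromo-9-(furan-3-yl)-6-methylnona-2,6-dienoate
Product: 18 methyl (2E,6E)-2-[(4S)-5-(acetyloxy)-4-methylpentyl]-9-(furan-3-yl)-6-methylnona-2,6-dienoate, via (2S)-5-(9-borabicyclo[3.3.1]nonan-9-yl)-2-methylpentyl acetate 17 (not isolated)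
Conditions: 5 (1.5 equiv), 9-BBN (1.4 equiv), THF, 0 °C → rt; then 16, Pd(dppf)Cl2·CH2Cl2 (5 mol %), AsPh3, Cs2CO3, DMF/THF/H2O, rt
Reagents that add atoms: 9-borabicyclo[3.3.1]nonane B1C2CCCC1CCC2 (boron framework stays only in 17; 18 keeps only a hydrogen from it)
Why: Anti-Markovnikov hydroboration of the terminal alkene followed by B-alkyl Suzuki–Miyaura coupling, in which the ester α-carbon of the vinyl bromide is the electrophile and the C–Br geometry is retained, so the new chain ends up cis to C4 and the (2E)-enoate of the target results with the remote stereocentre untouched.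

**Compound list**
1 | propanal | CCC=O | starting material
2 | allyltrimethylsilane | C=CC[Si](C)(C)C | starting material
3 | (S)-2-methylpent-4-enal | C=CC[C@H](C)C=O | intermediate
4 | (S)-2-methylpent-4-en-1-ol | C=CC[C@H](C)CO | intermediate
5 | (S)-2-methylpent-4-en-1-yl acetate | C=CC[C@H](C)COC(C)=O | intermediate
6 | furan-3-ylmethanol | OCc1ccoc1 | starting material
7 | furan-3-ylmethyl methanesulfonate | CS(=O)(=O)OCc1ccoc1 | intermediate
8 | 3-(chloromethyl)furan | ClCc1ccoc1 | intermediate
9 | geranyl acetate, (2E)-3,7-dimethylocta-2,6-dien-1-yl acetate | CC(=O)OC/C=C(\C)CCC=C(C)C | starting material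
10 | (2E)-5-(3,3-dimethyloxiran-2-yl)-3-methylpent-2-en-1-yl acetate (racemic at the epoxide) | CC(=O)OC/C=C(\C)CCC1OC1(C)C | intermediate
11 | (furan-3-ylmethyl)magnesium chloride | Cl[Mg]Cc1ccoc1 | intermediate
12 | 3-[(3E)-6-(3,3-dimethyloxiran-2-yl)-4-methylhex-3-en-1-yl]furan (racemic at the epoxide) | CC1(C)OC1CC/C(C)=C/CCc1ccoc1 | intermediate
13 | (4E)-7-(furan-3-yl)-4-methylhept-4-enal | O=CCC/C(C)=C/CCc1ccoc1 | intermediate
14 | methyl (triphenylphosphoranylidene)acetate | COC(=O)C=P(c1ccccc1)(c1ccccc1)c1ccccc1 | starting material
15 | methyl bromo(triphenylphosphoranylidene)acetate | COC(=O)C(Br)=P(c1ccccc1)(c1ccccc1)c1ccccc1 | intermediate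
16 | methyl (2Z,6E)-2-bromo-9-(furan-3-yl)-6-methylnona-2,6-dienoate | COC(=O)/C(Br)=C/CC/C(C)=C/CCc1ccoc1 | intermediate
17 | (2S)-5-(9-borabicyclo[3.3.1]nonan-9-yl)-2-methylpentyl acetate | CC(=O)OC[C@@H](C)CCCB1C2CCCC1CCC2 | intermediate
18 | methyl (2E,6E)-2-[(4S)-5-(acetyloxy)-4-methylpentyl]-9-(furan-3-yl)-6-methylnona-2,6-dienoate | COC(=O)/C(=C/CC/C(C)=C/CCc1ccoc1)CCC[C@H](C)COC(C)=O | target

**Step count and risks**
Total: 8 steps. Longest linear sequence: 5 steps (6 → 8 → 12 → 13 → 16 → 18, or 9 → 10 → 12 → 13 → 16 → 18); the chiral fragment (1 → 4 → 5) joins in step 8.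

Most likely to fail:

Step 1. Propanal is small and volatile, and the ee (expected about 90%) may fall short of a single-enantiomer standard. The fallback sets the stereocentre by an auxiliary-controlled azaenolate alkylation of normal polarity. It sets out from 1: condensation with SAMP gives the propanal SAMP-hydrazone, (S)-2-(methoxymethyl)-1-[(E)-propylideneamino]pyrrolidine F1. LDA in THF at 0 °C, then allyl bromide at −100 °C, gives the allylated hydrazone, (S)-2-(methoxymethyl)-1-{(E)-[(2S)-2-methylpent-4-en-1-ylidene]amino}pyrrolidine F2, expected in de of at least 95%. Two-phase cleavage with saturated aqueous oxalic acid and ether releases the aldehyde, and the fallback comes back to the route at 3, which is reduced to 4 as in step 1.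

Step 5. The Grignard reagent may attack the acetate carbonyl, give SN2′ product or dimerise. The fallback exchanges the polarity of the two partners and alkylates a sulfone-stabilised allyl anion. It sets out from 10: Pd(PPh3)4-catalysed substitution of the allylic acetate by sodium p-toluenesulfinate gives the allyl sulfone, 2,2-dimethyl-3-[(3E)-3-methyl-5-(4-methylbenzenesulfonyl)pent-3-en-1-yl]oxirane F3. Deprotonation with n-BuLi in THF at −78 °C and alkylation with 8 gives the furylmethylated sulfone, 3-[(3E)-6-(3,3-dimethyloxiran-2-yl)-4-methyl-2-(4-methylbenzenesulfonyl)hex-3-en-1-yl]furan F4. Pd(dppp)Cl2-catalysed hydride desulfonylation (LiBHEt3, THF, 0 °C, short reaction time) delivers hydride to the less substituted allyl terminus, keeps the alkene position and E geometry, and comes back to the route at 12.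

Step 8. The α-bromo-enoate may undergo protodebromination, the alkyl-palladium may β-eliminate, or the base may partly cleave the acetate. The fallback gives up the cross-coupling for a classical Wittig olefination. It sets out from 5: hydroboration to 17 as in step 8 and oxidation with NaBO3·4H2O gives (2S)-5-hydroxy-2-methylpentyl acetate F5. Iodine, PPh3 and imidazole give (2S)-5-iodo-2-methylpentyl acetate F6. Heating F6 with two equivalents of 14 in ethyl acetate (alkylation, then transylidation) gives the α-alkylated stabilised ylide, methyl (6S)-7-(acetyloxy)-6-methyl-2-(triphenylphosphoranylidene)heptanoate F7. F7 and aldehyde 13 in toluene at 90 °C give the (E)-enoate selectively, and the fallback comes back to the route at 18.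

**Further compounds**
F1 | step 1 | (S)-2-(methoxymethyl)-1-[(E)-propylideneamino]pyrrolidine | CC/C=N/N1CCC[C@H]1COC
F2 | step 1 | (S)-2-(methoxymethyl)-1-{(E)-[(2S)-2-methylpent-4-en-1-ylidene]amino}pyrrolidine | C=CC[C@H](C)/C=N/N1CCC[C@H]1COC
F3 | step 5 | 2,2-dimethyl-3-[(3E)-3-methyl-5-(4-methylbenzenesulfonyl)pent-3-en-1-yl]oxirane (racemic at the epoxide) | Cc1ccc(cc1)S(=O)(=O)C/C=C(\C)CCC1OC1(C)C
F4 | step 5 | 3-[(3E)-6-(3,3-dimethyloxiran-2-yl)-4-methyl-2-(4-methylbenzenesulfonyl)hex-3-en-1-yl]furan (mixture of diastereomers, racemic) | Cc1ccc(cc1)S(=O)(=O)C(Cc1ccoc1)/C=C(\C)CCC1OC1(C)C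
F5 | step 8 | (2S)-5-hydroxy-2-methylpentyl acetate | OCCC[C@H](C)COC(C)=O
F6 | step 8 | (2S)-5-iodo-2-methylpentyl acetate | ICCC[C@H](C)COC(C)=O
F7 | step 8 | methyl (6S)-7-(acetyloxy)-6-methyl-2-(triphenylphosphoranylidene)heptanoate | COC(=O)C(CCC[C@H](C)COC(C)=O)=P(c1ccccc1)(c1ccccc1)c1ccccc1
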